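**Plan**
1. Retrosynthesis: cut the C4'–CH3 and C5'–Br bonds of ring B (back to a silyl enol ether C4'=C5') and the exocyclic C=CH2 (back to a ketone); then cut ring B at C1'–C6' and C2'–C3' ([4+2]); then the vinyl–carbonyl bond; finally the C6–CH2 bond of ring A, which leads to (S)-carvone.
2. Forward: ring A is taken from (S)-carvone and finished first (side chain, then the diol). The chain is extended to a vinyl ketone, and ring B is closed last by Diels–Alder reaction with 2-(triisopropylsilyloxy)butadiene, followed by methylenation, bromination and methyl addition.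
3. Enabling feature: in ring B the methine C1' is 1,4 to the methyl carbinol carbon C4' and 1,3 to the CHBr carbon C5'. This is the pattern of the para adduct of a 2-silyloxydiene, whose enol ether double bond C4'=C5' fixes where CH3 and Br enter and is the only thing that keeps C1' stereogenic.
4. Stereochemistry: C5 from carvone; C6 by alkylation trans to isopropenyl; C2 by nucleophilic epoxidation anti to isopropenyl; C1 by axial hydride delivery; C1' by the chiral oxazaborolidinium catalyst; C5' by equilibration to the equatorial bromide; C4' by equatorial methyl addition.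

Key step: step 10

Locants: ring A is numbered as in carvone (C1 = CHOH, C2 = C(CH3)OH, C5 = CH-isopropenyl, C6 = CH bearing the side chain). Ring B: C1' = methine, C2'/C3' = CH2, C4' = C(CH3)OH, C5' = CHBr, C6' = CH2.

Assumption: the cationic oxazaborolidine is taken to bind the alkyl vinyl ketone as it binds acrylates, for which the (S)-catalyst is taken to give the (R)-cyclohex-3-ene adduct with butadiene. On that basis the (S)-catalyst is specified; the antipode would be used if the sense proved opposite.

**Step 1**
Reactants: 1 (S)-carvone; 2 tert-butyl bromoacetate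
Product: 3 tert-butyl 2-[(1R,6S)-3-methyl-2-oxo-6-(prop-1-en-2-yl)cyclohex-3-en-1-yl]acetate
Conditions: LDA, THF, −78 °C; then 2, −78 → −20 °C
Reagents that add atoms: none
Why: Kinetic α'-deprotonation gives the cross-conjugated lithium enolate, whose SN2 alkylation should occur anti to the adjacent isopropenyl group and so set C6 trans to C5, the diequatorial and also thermodynamic arrangement.

**Step 2**
Reactants: 3
Product: 4 epoxy ketone (2,3-epoxide on the face opposite isopropenyl, cis to the side chain)
Conditions: 30% H2O2, NaOH (cat.), MeOH, 0 °C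
Reagents that add atoms: hydrogen peroxide, OO
Why: In this Weitz–Scheffer nucleophilic epoxidation hydroperoxide should add axially to C3 opposite the C5 isopropenyl group, setting the future C2–O bond trans to isopropenyl, while the base keeps C6 trans and the tert-butyl ester resists it.

**Step 3**
Reactants: 4
Product: 5 epoxy alcohol (C1–OH trans to the epoxide oxygen and to the side chain, cis to isopropenyl)
Conditions: NaBH4, CeCl3·7H2O, MeOH, −40 → 0 °C
Reagents that add atoms: none
Why: In this Luche-type reduction hydride should add axially to C1, away from the C2 methyl and the axial C6–H, giving the equatorial alcohol trans to both the epoxide oxygen and the side chain.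

**Step 4**
Reactants: 5
Product: 6 (1S,2S,3R,4S)-3-(2-hydroxyethyl)-1-methyl-4-(prop-1-en-2-yl)cyclohexane-1,2-diol
Conditions: LiEt3BH (6 equiv), THF, 0 → 45 °C; aq. NaOH work-up
Reagents that add atoms: none
Why: This SN2-type trialkylborohydride should open the trisubstituted epoxide at the less substituted C3, leaving the tertiary C2–O bond and its configuration untouched, and reduce the ester to the primary alcohol in the same operation; no stereocentre is formed.

**Step 5**
Reactants: 6
Product: 8 trans-fused hydroxy γ-lactone, via lactol 7 (not isolated)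
Conditions: TEMPO (20 mol %), PhI(OAc)2, CH2Cl2, rt
Reagents that add atoms: none
Why: Oxoammonium oxidation is selective for the primary alcohol; the aldehyde should close onto the neighbouring equatorial C1 hydroxyl and the lactol be oxidised on to the lactone (oxidative lactonisation of a 1,4-diol), leaving the tertiary alcohol and the alkene untouched.

**Step 6**
Reactants: 8
Product: 9 N-methoxy-N-methyl-2-[(1R,2S,3S,6S)-2,3-dihydroxy-3-methyl-6-(prop-1-en-2-yl)cyclohexyl]acetamide
Conditions: MeNH(OMe)·HCl, AlMe3, CH2Cl2, 0 °C → rt; Rochelle salt work-up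
Reagents that add atoms: N,O-dimethylhydroxylamine hydrochloride, CNOC.Cl
Why: Aluminium amide aminolysis of a lactone (Weinreb amide formation) should open the strained trans-fused ring and release the C1 hydroxyl without touching a stereocentre.

**Step 7**
Reactants: 9
Product: 10 bis(triethylsilyl) ether of 9
Conditions: TESOTf, 2,6-lutidine, CH2Cl2, −78 → 0 °C
Reagents that add atoms: triethylsilyl triflate, CC[Si](CC)(CC)OS(=O)(=O)C(F)(F)F
Why: Silyl triflate silylation caps the secondary and the tertiary hydroxyl, which prevents relactonisation and removes the protic groups that would quench the Grignard reagent and the boron catalyst.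

**Step 8**
Reactants: 10
Product: 11 ring-A vinyl ketone (dienophile)
Conditions: CH2=CHMgBr, THF, −20 → 0 °C; inverse quench into cold aq. KHSO4
Reagents that add atoms: vinylmagnesium bromide, C=C[Mg]Br
Why: In this Weinreb ketone synthesis the chelated tetrahedral intermediate prevents over-addition, and the cold acidic inverse quench keeps the released amine from adding to the new enone.

**Step 9**
Reactants: 12 methyl vinyl ketone
Product: 13 2-(triisopropylsilyloxy)buta-1,3-diene
Conditions: TIPSOTf, Et3N, Et2O, 0 °C → rt
Reagents that add atoms: triisopropylsilyl triflate, CC(C)[Si](C(C)C)(C(C)C)OS(=O)(=O)C(F)(F)F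
Why: Soft enolisation and O-silylation of the methyl ketone should give the cross-conjugated 2-silyloxydiene, the bulky silyl group making the diene and the later enol ether robust.

**Step 10**
Reactants: 11 ring-A vinyl ketone; 13 2-(triisopropylsilyloxy)buta-1,3-diene
Product: 14 para cycloadduct (ring B as the C4'=C5' triisopropylsilyl enol ether, C1' R)
Conditions: (S)-o-tolyl oxazaborolidine from (S)-α,α-diphenylprolinol, Tf2NH (20 mol %, slight deficit of acid), CH2Cl2, −78 °C; Et3N quench
Reagents that add atoms: none
Why: The boron cation binds the ketone oxygen of 11 syn to the vinyl group and holds the s-trans enone over one aryl group, and the diene adds in an asynchronous concerted [4+2] in which the C2'–C3' bond (enol ether CH2 terminus to enone β-carbon) runs ahead of C1'–C6'; a Mukaiyama–Michael addition followed by ring closure would give the same adduct. The closest known reaction type is the oxazaborolidinium-catalysed enantioselective Diels–Alder reaction of 2-silyloxybutadienes with acrylates and vinyl ketones. Ring B, the only ring formed, closes as a six-membered carbocycle by intermolecular [4+2] cycloaddition, both σ-bonds being made in the one step. The one new stereocentre, C1', is set by the catalyst, which shields one face of the dienophile α-carbon; the ring-A stereocentres are three or more bonds away and should neither help nor hinder. The step needs para regioselectivity, secured by the 2-silyloxy donor whose largest HOMO coefficient lies on the adjacent CH2 terminus, chemoselectivity for the vinyl ketone over the unactivated isopropenyl group, and survival of the enol ether, secured by the bulky silyl group, the deficit of acid and the amine quench. Because C1' is stereogenic only while the C4'=C5' enol ether distinguishes the two ring arms, the adduct is carried on without hydrolysis.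

**Step 11**
Reactants: 14
Product: 15 methylenated enol ether (triene)
Conditions: Tebbe reagent, pyridine, THF/toluene, −40 → 0 °C
Reagents that add atoms: Tebbe reagent, C[Al-]1(C)C[Ti]([Cl+]1)(C1C=CC=C1)C1C=CC=C1
Why: Titanium methylidene (Tebbe) methylenation should convert the hindered ketone to the 1,1-disubstituted alkene under non-basic conditions, so the enolisable C1' centre is not epimerised and the silyl groups survive.

**Step 12**
Reactants: 15
Product: 17 equatorial bromoketone (Br cis to the C1' substituent), via axial bromoketone 16 (not isolated)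
Conditions: NBS, NaHCO3, THF, −78 → −20 °C; then LiBr, DMF, rt; chromatography, axial epimer returned to LiBr/DMF
Reagents that add atoms: N-bromosuccinimide, O=C1CCC(=O)N1Br; lithium bromide, [Li+].[Br-]
Why: Electrophilic bromination of the silyl enol ether is regiospecific for C5' and should deliver bromine axially, trans to the C1' substituent, after which degenerate SN2 bromide exchange at C5' (Finkelstein-type epimerisation, no enolisation and no migration to C3') equilibrates the epimers in a polar lithium-containing medium that favours the dipole-aligned equatorial bromide.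

**Step 13**
Reactants: 17
Product: 18 bis(triethylsilyl) ether of the target
Conditions: MeMgBr, CeCl3, THF, −78 °C; AcOH quench at −78 °C
Reagents that add atoms: methylmagnesium bromide, C[Mg]Br
Why: Organocerium 1,2-addition avoids enolisation and halogen–metal exchange of the α-bromoketone, and equatorial attack on the chair with Br and the C1' substituent equatorial should place CH3 equatorial and OH axial, the cis-bromohydrin usual for organometallic additions to 2-halocyclohexanones.

**Step 14**
Reactants: 18
Product: 19 target
Conditions: HF·pyridine, pyridine, THF, 0 °C → rt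
Reagents that add atoms: none
Why: Buffered fluoride desilylation should remove both triethylsilyl ethers without base, which could trigger semipinacol loss of bromide, and without strong acid, which could ionise the tertiary alcohols or isomerise the 1,1-disubstituted alkenes.

**Compound list**
1 | (S)-carvone | CC1=CC[C@@H](CC1=O)C(C)=C | starting material
2 | tert-butyl bromoacetate | BrCC(=O)OC(C)(C)C | starting material
3 | tert-butyl 2-[(1R,6S)-3-methyl-2-oxo-6-(prop-1-en-2-yl)cyclohex-3-en-1-yl]acetate | CC(C)(C)OC(=O)C[C@@H]1[C@@H](C(=C)C)CC=C(C)C1=O | intermediate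
4 | epoxy ketone, epoxide trans to isopropenyl | CC(C)(C)OC(=O)C[C@@H]1[C@@H](C(=C)C)C[C@@H]2O[C@]2(C)C1=O | intermediate
5 | epoxy alcohol, C1–OH trans to epoxide oxygen and side chain | CC(C)(C)OC(=O)C[C@@H]1[C@@H](C(=C)C)C[C@@H]2O[C@]2(C)[C@H]1O | intermediate
6 | (1S,2S,3R,4S)-3-(2-hydroxyethyl)-1-methyl-4-(prop-1-en-2-yl)cyclohexane-1,2-diol | OCC[C@@H]1[C@@H](C(=C)C)CC[C@](C)(O)[C@H]1O | intermediate
7 | lactol (trans-fused, anomers), tertiary OH free | OC1C[C@@H]2[C@@H](C(=C)C)CC[C@](C)(O)[C@H]2O1 | intermediate
8 | trans-fused hydroxy γ-lactone (C1–O in the lactone, C2–OH free) | O=C1C[C@@H]2[C@@H](C(=C)C)CC[C@](C)(O)[C@H]2O1 | intermediate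
9 | N-methoxy-N-methyl-2-[(1R,2S,3S,6S)-2,3-dihydroxy-3-methyl-6-(prop-1-en-2-yl)cyclohexyl]acetamide | CON(C)C(=O)C[C@@H]1[C@@H](C(=C)C)CC[C@](C)(O)[C@H]1O | intermediate
10 | bis(triethylsilyl) ether of 9 | CON(C)C(=O)C[C@@H]1[C@@H](C(=C)C)CC[C@](C)(O[Si](CC)(CC)CC)[C@H]1O[Si](CC)(CC)CC | intermediate
11 | ring-A vinyl ketone, diol as bis(triethylsilyl) ether | C=CC(=O)C[C@@H]1[C@@H](C(=C)C)CC[C@](C)(O[Si](CC)(CC)CC)[C@H]1O[Si](CC)(CC)CC | intermediate
12 | methyl vinyl ketone | CC(=O)C=C | starting material
13 | 2-(triisopropylsilyloxy)buta-1,3-diene | C=CC(=C)O[Si](C(C)C)(C(C)C)C(C)C | intermediate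
14 | para cycloadduct, ring B as C4'=C5' silyl enol ether, C1' R | O=C(C[C@@H]1[C@@H](C(=C)C)CC[C@](C)(O[Si](CC)(CC)CC)[C@H]1O[Si](CC)(CC)CC)[C@@H]2CCC(O[Si](C(C)C)(C(C)C)C(C)C)=CC2 | intermediate
15 | methylenated enol ether | C=C(C[C@@H]1[C@@H](C(=C)C)CC[C@](C)(O[Si](CC)(CC)CC)[C@H]1O[Si](CC)(CC)CC)[C@@H]2CCC(O[Si](C(C)C)(C(C)C)C(C)C)=CC2 | intermediate
16 | axial bromoketone, Br trans to the C1' substituent | C=C(C[C@@H]1[C@@H](C(=C)C)CC[C@](C)(O[Si](CC)(CC)CC)[C@H]1O[Si](CC)(CC)CC)[C@@H]2CCC(=O)[C@@H](Br)C2 | intermediate
17 | equatorial bromoketone, Br cis to the C1' substituent | C=C(C[C@@H]1[C@@H](C(=C)C)CC[C@](C)(O[Si](CC)(CC)CC)[C@H]1O[Si](CC)(CC)CC)[C@@H]2CCC(=O)[C@H](Br)C2 | intermediate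
18 | bis(triethylsilyl) ether of the target (cis-bromohydrin in ring B) | C=C(C[C@@H]1[C@@H](C(=C)C)CC[C@](C)(O[Si](CC)(CC)CC)[C@H]1O[Si](CC)(CC)CC)[C@@H]2CC[C@](C)(O)[C@H](Br)C2 | intermediate
19 | (1S,2S,3R,4S)-3-{2-[(1R,3R,4S)-3-bromo-4-hydroxy-4-methylcyclohexyl]prop-2-en-1-yl}-1-methyl-4-(prop-1-en-2-yl)cyclohexane-1,2-diol | C=C(C[C@@H]1[C@@H](C(=C)C)CC[C@](C)(O)[C@H]1O)[C@@H]1CC[C@](C)(O)[C@H](Br)C1 | target

Total steps: 14. Longest linear sequence: 13 (steps 1–8 and 10–14).

**Steps most likely to fail**

Step 12. The bromide-exchange equilibrium may settle mainly on the axial epimer, the usual preference of 2-bromocyclohexanones, so that supply of the equatorial bromide would depend on repeated recycling. The fallback replaces thermodynamic by kinetic control. Starting from 16 (or the 16/17 mixture), soft enolisation toward the more acidic brominated carbon (TMSOTf, Et3N, CH2Cl2, 0 °C) should give the 2-bromo trimethylsilyl enol ether F1. Fluoride cleavage in the presence of acetic acid (TBAF 1 equiv, AcOH, THF, −78 °C) then protonates the bromo-enolate irreversibly and axially at C5', which leaves bromine equatorial, and the route is rejoined at 17.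

Step 4. Hydride delivery to the tertiary epoxide carbon (the trans-diaxial opening mode of the preferred half-chair), or migration of the epoxide by attack of the C1 alkoxide before reduction, would give regioisomeric diols. The fallback changes the nucleophile and the way the C3–H bond is made. From 5, sodium phenylselenide (PhSeSePh, NaBH4, EtOH, reflux) should open the epoxide at the secondary carbon C3 to the hydroxy selenide F2. Tin hydride reduction (Bu3SnH, AIBN, toluene, 80 °C) replaces selenium by hydrogen to give the dihydroxy tert-butyl ester F3, and LiAlH4 (THF, 0 °C) reduces the ester, returning to 6.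

Step 10. Enantiofacial discrimination at the dienophile α-carbon may be insufficient, through competitive binding of the catalyst by the silyl ether oxygens or an uncatalysed background reaction. The fallback sets C1' by desymmetrising enolisation instead. Compounds 11 and 13 are combined with an achiral Lewis acid (Me2AlCl, CH2Cl2, −78 °C) to give 14 together with the C1' epimer of the cycloadduct F4. Tebbe methylenation as in step 11 gives 15 together with the C1' epimer of the methylenated enol ether F5. Cleavage of the enol ether (TBAF 1 equiv, AcOH, THF, −78 °C) converges both on the ring-B ketone F6, in which C1' is no longer stereogenic. A chiral lithium amide (lithium (S,S)-bis(1-phenylethyl)amide, LiCl, TMSCl in situ, THF, −100 °C; enantiomer chosen by analogy with 4-substituted cyclohexanones) then deprotonates one ring arm selectively to give the trimethylsilyl enol ether F7 with the C4'=C5' double bond. F7 takes the place of 15 in step 12 and the route is rejoined at 17.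

**Further compounds**
F1 | step 12 | 2-bromo trimethylsilyl enol ether | C=C(C[C@@H]1[C@@H](C(=C)C)CC[C@](C)(O[Si](CC)(CC)CC)[C@H]1O[Si](CC)(CC)CC)[C@@H]2CCC(O[Si](C)(C)C)=C(Br)C2
F2 | step 4 | hydroxy selenide | CC(C)(C)OC(=O)C[C@@H]1[C@@H](C(=C)C)C[C@@H]([Se]c2ccccc2)[C@](C)(O)[C@H]1O
F3 | step 4 | dihydroxy tert-butyl ester | CC(C)(C)OC(=O)C[C@@H]1[C@@H](C(=C)C)CC[C@](C)(O)[C@H]1O
F4 | step 10 | C1' epimer of the cycloadduct | O=C(C[C@@H]1[C@@H](C(=C)C)CC[C@](C)(O[Si](CC)(CC)CC)[C@H]1O[Si](CC)(CC)CC)[C@H]2CCC(O[Si](C(C)C)(C(C)C)C(C)C)=CC2
F5 | step 10 | C1' epimer of the methylenated enol ether | C=C(C[C@@H]1[C@@H](C(=C)C)CC[C@](C)(O[Si](CC)(CC)CC)[C@H]1O[Si](CC)(CC)CC)[C@H]2CCC(O[Si](C(C)C)(C(C)C)C(C)C)=CC2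
F6 | step 10 | ring-B ketone | C=C(C[C@@H]1[C@@H](C(=C)C)CC[C@](C)(O[Si](CC)(CC)CC)[C@H]1O[Si](CC)(CC)CC)C2CCC(=O)CC2
F7 | step 10 | trimethylsilyl enol ether | C=C(C[C@@H]1[C@@H](C(=C)C)CC[C@](C)(O[Si](CC)(CC)CC)[C@H]1O[Si](CC)(CC)CC)[C@@H]2CCC(O[Si](C)(C)C)=CC2
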